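## Analysis of the target

The target is an achiral benzophenone with three rings in a row: ring A is a 2-ethyl-4,6-dihydroxyphenyl group, ring B is a benzene ring carrying the ketone at C1, a hydroxyl at C2 and a methylene at C6, and ring C is a 4-hydroxy-2H-pyran-2-one bound through its C6 to that methylene. There is no stereocentre and no alkene geometry, so the problem is one of connectivity and chemoselectivity. The ketone carbon has four ortho neighbours (ethyl and hydroxyl on ring A, hydroxyl and the pyranylmethyl group on ring B), so acylating a finished ring A would be hindered and regiochemically uncertain. The sensitive groups are the 4-hydroxy-2-pyranone, a lactone that opens in aqueous base, and the methylene between rings B and C, which is benzylic and vinylogously alpha to the lactone carbonyl and therefore acidic. The electron-rich resorcinol ring A is open to electrophiles and oxidants, and a 2,2'-dioxygenated benzophenone closes to a xanthone when a phenoxide on one ring faces a leaving group on the other. The strategy rests on ring A: its C1 (acyl), C2 (ethyl), C4 and C6 (oxygen) form the pattern of a 5-alkylresorcinol acylated next to the alkyl group, which is the aromatized form of a 4-aroyl-5-ethylcyclohexane-1,3-dione. That dione can be assembled from an aroylacetate and a six-carbon enone with the ketone already in place, so ring A is never acylated.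

## Retrosynthetic reasoning

**15 to 14.** The four hydroxyl groups of target 15 are traced back to four methyl ethers in 14; only O–CH3 bonds are cut. Methyl is chosen because three of the four come at no cost: the ring B ether from acid 1, the pyranone ether from 11, and the ring A para ether from the aromatization. The forward cleavage has to be acidic, because a phenoxide ortho to the ketone could attack the other ring and aqueous base would open the lactone.

**14 to 10 and 13.** The bond between C6 of ring B and the methylene carbon is cut. This detaches ring C complete, so it can come from commercial pyranone 11 through bromide 12 and zinc reagent 13. Cutting the other methylene bond would need a benzylic metal ortho to a ketone, and cutting at the ketone would bring back the hindered acylation. The forward reaction is a palladium-catalysed sp2–sp3 coupling of 13 with aryl bromide 10 that must leave the lactone and the diaryl ketone untouched.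

**10 to 9 to 8.** No skeletal bond is cut. The ortho methyl ether of 10 is removed to give phenol 9, and the arene of 9 is traced back to the cyclohexane-1,3-dione 8 by adding two hydrogens and removing the para O-methyl group. This turns "acylate an arene next to its ethyl group" into a ring-forming problem. The forward dehydrogenation must spare the aryl bromide and erases both stereocentres of 8.

**8 to 5 and 6.** Two ring bonds of 8 are cut: C4–C5 (between the aroyl-bearing and ethyl-bearing carbons) and C2–C3 (between the central methylene and the carbonyl next to C4). This gives keto ester 5 as a three-carbon donor carrying the ketone and ring B, and enone 6 as the partner supplying the ethyl group and the remaining three ring carbons. The forward reaction must form both bonds in one operation and close through the ester of 5, not through its aryl ketone.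

**5 to 2 and 3, and 2 to 1.** The bond between the aryl ketone carbon and the alpha carbon of 5 is cut, leading to acid chloride 2 and malonate half-ester salt 3 with decarboxylation; 2 comes from commercial acid 1. The bromine of 1 is the later coupling handle and is inert until step 7.

**12 to 11.** The C–Br bond of 12 is cut, leading to the methyl group of 11, which is the only sp3 C–H position in that molecule.

## Alternatives that were turned down

**Alternative 1:** Ring B is cut at two bonds: between its hydroxyl-bearing and ketone-bearing carbons, and between its side-chain-bearing carbon and the neighbouring CH. The forward step is a Diels–Alder reaction of the diene A1, 3-hydroxy-2H-pyran-2-one, with the ynone A2, 5-[(tert-butyldimethylsilyl)oxy]-1-(2-ethyl-4,6-dimethoxyphenyl)pent-2-yn-1-one. Loss of CO2 from the bicyclic lactone would then give the phenol A3, [2-(2-((tert-butyldimethylsilyl)oxy)ethyl)-6-hydroxyphenyl](2-ethyl-4,6-dimethoxyphenyl)methanone.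
- For: the polarity match is clear (the nucleophilic C6 of A1 pairs with the beta carbon of A2), so one regiochemistry is expected. The crowded 1,2,3-pattern of ring B arrives in one step, and the phenol of A3 is free.
- Against: the aroyl unit of A2 still has to be attached to a ring A arene by acylation or addition chemistry, which is the problem the chosen route avoids. The carbonyl of A2 sits on a di-ortho-substituted ring and is twisted, so the internal alkyne is a sluggish dienophile. A3 carries only a two-carbon stub where ring C belongs; desilylation, oxidation, four-carbon extension and lactonization would add five or more steps beside a free phenol.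
- Comparison: A3 is stronger in that ring B needs no protection and no coupling beside the aroyl group. The chosen route offers ring C in one coupling from a commercial pyranone and a ring A that is never acylated.

**Alternative 2:** Ring C is cut at its O1–C6 bond, which leads back to the ynone keto ester A4, tert-butyl 6-[2-(2-ethyl-4,6-dimethoxybenzoyl)-3-methoxyphenyl]-3-oxohex-4-ynoate. In the forward step a cationic monovalent gold centre activates the alkyne of A4, the ester carbonyl oxygen adds 6-endo-dig to the alkyne carbon bearing the benzylic methylene, and the tert-butyl group leaves as the alkene. The product would be the pyranone A5, 6-[2-(2-ethyl-4,6-dimethoxybenzoyl)-3-methoxybenzyl]-4-hydroxy-2H-pyran-2-one.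
- For: in A5 the pyranone appears under neutral catalytic conditions with its hydroxyl free, so no vinylogous ester has to be cleaved. On this point it is stronger than the chosen route.
- Against: the methylene of A4 is benzylic and propargylic to an ynone, so it is prone to prototropic shift to an allenyl ketone under the basic conditions needed to build it. Making A4 needs a propargylation next to the hindered ketone and a keto ester acylation, more steps than one cross-coupling. The benzophenone oxygen can add to the activated alkyne in a competing 6-exo closure. The three aryl methyl ethers of A5 must still be cleaved afterwards, and the construction of ring A is not addressed.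
- Comparison: A5 differs from compound 14 of the chosen route only by one methyl ether on ring C. The chosen route pays for that ether and in return gets ring C intact in two steps from a commercial compound, with ring A built without acylation.

**Alternative 3:** Ring A is cut at the bond between its ketone-bearing and ethyl-bearing carbons. The precursor is the pyranone A6, 2-[2-(2-allyl-6-methoxyphenyl)-2-oxoethyl]-6-ethyl-4H-pyran-4-one. Aqueous KOH opens A6 to the enolized tetraketone A7, 1-(2-allyl-6-methoxyphenyl)nonane-1,3,5,7-tetraone, whose C2 methylene adds to the C7 carbonyl. Loss of water would give the benzophenone A8, (2-allyl-6-methoxyphenyl)(2-ethyl-4,6-dihydroxyphenyl)methanone.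
- For: the closure is redox-neutral and A8 has ring A with both phenols free, so it is stronger than the chosen route on oxidation and protecting-group economy. It uses the same steric shielding of the aryl ketone.
- Against: A7 has several nucleophilic methylenes and four carbonyls. Closure of C8 onto C3 would give an isomeric arene, and reclosure to pyranones competes. A6 needs its own multi-step synthesis with a hindered acylation. The allyl group can move into conjugation in hot aqueous KOH. The allyl group of A8 must then be cleaved oxidatively beside a free resorcinol, and ring C must be built in several further steps.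
- Comparison: A8 is reached without any oxidation, but the chosen annulation has only one competing closure to suppress, both partners are at hand in at most two steps, and ring C is bought.

Key step: step 3

Remark: the target has no stereocentre. Compound 8 is drawn as the triketone although it should exist largely as enol tautomers, and its two stereocentres are racemic and transient.

## Route

**Step 1**
Reactants: 1 2-bromo-6-methoxybenzoic acid
Product: 2 2-bromo-6-methoxybenzoyl chloride
Conditions: (COCl)2, DMF (cat.), CH2Cl2, 0 °C to 25 °C; concentrate
Reagents that add atoms: oxalyl chloride, ClC(=O)C(=O)Cl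
Why: Acid chloride formation through the chloroiminium salt from DMF and oxalyl chloride; the di-ortho-substituted acid is taken to its most reactive acyl form so that the hindered acylation of step 2 is not limiting.

**Step 2**
Reactants: 2 2-bromo-6-methoxybenzoyl chloride; 3 potassium methyl malonate
Product: 5 methyl 3-(2-bromo-6-methoxyphenyl)-3-oxopropanoate, via acylmalonic half-ester 4 (not isolated)
Conditions: 3, MgCl2, Et3N, MeCN, 25 °C; then 2, 0 °C to 25 °C; aq HCl
Reagents that add atoms: none
Why: C-acylation of the chelated magnesium enolate of the malonate half-ester (malonic half-ester synthesis of beta-keto esters); chelation by magnesium favours C- over O-acylation, and 4 loses CO2 on acidic work-up.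

**Step 3**
Reactants: 5 methyl 3-(2-bromo-6-methoxyphenyl)-3-oxopropanoate; 6 (E)-hex-3-en-2-one
Product: 8 rac-trans-4-(2-bromo-6-methoxybenzoyl)-5-ethylcyclohexane-1,3-dione, via Michael adduct 7 (not isolated)
Conditions: NaOMe (1.2–1.5 equiv), MeOH, 25 °C then reflux; aq HCl
Reagents that add atoms: none
Why: This is a tandem Michael addition and intramolecular Claisen condensation, the reaction by which malonates and alk-3-en-2-ones give 5-alkylcyclohexane-1,3-diones, here run with an aroylacetate donor. NaOMe turns 5 into its stabilized enolate, whose alpha carbon adds to C4 of enone 6 and forms the C4–C5 bond of the ring in adduct 7. Proton exchange in methanol then provides the terminal methyl ketone enolate of 7, whose CH2 carbon attacks the ester carbonyl in a 6-(enolendo)-exo-trig closure; loss of methoxide forms the C2–C3 bond and closes ring A as the cyclohexane-1,3-dione. Deprotonation of the product to its delocalized enolate makes the closure irreversible and pulls the reversible Michael step forward. The stereocentre at C5 is formed in the Michael addition without control and is racemic; the one at C4 lies between two carbonyl groups, equilibrates under the basic conditions and should settle trans to ethyl on steric grounds. Neither needs control because step 4 erases both. The selectivity required is Claisen closure onto the ester instead of aldol closure of the same enolate onto the aryl ketone (the Robinson mode). It is secured because that ketone carries bromine and methoxy in both ortho positions, which shields its carbon and twists it out of conjugation, because the aldol is reversible while the Claisen is not, and because the internal alpha-CH2 of the ketone could only form four-membered rings.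

**Step 4**
Reactants: 8 rac-trans-4-(2-bromo-6-methoxybenzoyl)-5-ethylcyclohexane-1,3-dione
Product: 9 (2-bromo-6-methoxyphenyl)(2-ethyl-6-hydroxy-4-methoxyphenyl)methanone
Conditions: I2 (1.2 equiv), MeOH, reflux
Reagents that add atoms: methanol, CO
Why: Iodine-mediated oxidative aromatization of a cyclohexane-1,3-dione: HI formed in the flask and methanol convert the unhindered C1 carbonyl into the vinylogous methyl ester, iodination next to the enone and loss of HI add the missing unsaturation, and tautomerization gives the arene. The C3 oxygen, chelated to the aroyl carbonyl, should stay a free phenol, and both stereocentres disappear.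

**Step 5**
Reactants: 9 (2-bromo-6-methoxyphenyl)(2-ethyl-6-hydroxy-4-methoxyphenyl)methanone
Product: 10 (2-bromo-6-methoxyphenyl)(2-ethyl-4,6-dimethoxyphenyl)methanone
Conditions: MeI, K2CO3, DMF, 25 °C
Reagents that add atoms: iodomethane, CI
Why: Williamson O-methylation of the chelated ortho-hydroxybenzophenone; at room temperature methylation should outrun displacement of the ortho bromide by the phenoxide, and any dimethyl ether already formed in step 4 is the same compound 10.

**Step 6**
Reactants: 11 4-methoxy-6-methyl-2H-pyran-2-one
Product: 12 6-(bromomethyl)-4-methoxy-2H-pyran-2-one
Conditions: NBS, AIBN (cat.), PhCF3, 80 °C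
Reagents that add atoms: N-bromosuccinimide, O=C1CCC(=O)N1Br
Why: Wohl–Ziegler radical bromination; the methyl group gives a radical delocalized over the pyranone, and radical-chain conditions in a non-polar solvent suppress ionic bromination at C3.

**Step 7**
Reactants: 12 6-(bromomethyl)-4-methoxy-2H-pyran-2-one; 10 (2-bromo-6-methoxyphenyl)(2-ethyl-4,6-dimethoxyphenyl)methanone
Product: 14 6-[2-(2-ethyl-4,6-dimethoxybenzoyl)-3-methoxybenzyl]-4-methoxy-2H-pyran-2-one, via pyranylmethylzinc bromide 13 (not isolated)
Conditions: 12, Zn, LiCl, THF, 0 °C to 25 °C; then 10, Pd(OAc)2 (cat.), SPhos (cat.), THF, 25 °C to 50 °C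
Reagents that add atoms: none
Why: Negishi sp2–sp3 coupling: LiCl-assisted insertion of zinc into the activated C–Br bond of 12 gives the heterobenzylic zinc reagent 13; oxidative addition of zerovalent palladium into the C–Br bond of 10 is helped by the ortho carbonyl, and transmetalation and reductive elimination form the aryl–CH2 bond. The zinc reagent tolerates the lactone and should not add to the tetra-ortho-substituted diaryl ketone.

**Step 8**
Reactants: 14 6-[2-(2-ethyl-4,6-dimethoxybenzoyl)-3-methoxybenzyl]-4-methoxy-2H-pyran-2-one
Product: 15 6-[2-(2-ethyl-4,6-dihydroxybenzoyl)-3-hydroxybenzyl]-4-hydroxy-2H-pyran-2-one (target)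
Conditions: BBr3 (excess), CH2Cl2, −78 °C to 0 °C; then H2O
Reagents that add atoms: none
Why: Lewis acid ether cleavage: BBr3 binds each ether oxygen and bromide removes the methyl group by SN2; the pyranone methoxy group is a vinylogous methyl ester and should cleave readily. Cold acidic conditions avoid base-promoted xanthone closure and lactone opening.

## Compound list

1 | 2-bromo-6-methoxybenzoic acid | COc1cccc(Br)c1C(O)=O | starting material
2 | 2-bromo-6-methoxybenzoyl chloride | COc1cccc(Br)c1C(Cl)=O | intermediate
3 | potassium methyl malonate | COC(=O)CC(=O)[O-].[K+] | starting material
4 | 2-(2-bromo-6-methoxybenzoyl)-3-methoxy-3-oxopropanoic acid (racemic, present as its magnesium chelate, not isolated) | COC(=O)C(C(O)=O)C(=O)c1c(OC)cccc1Br | intermediate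
5 | methyl 3-(2-bromo-6-methoxyphenyl)-3-oxopropanoate | COC(=O)CC(=O)c1c(OC)cccc1Br | intermediate
6 | (E)-hex-3-en-2-one | CC/C=C/C(C)=O | starting material
7 | methyl 2-(2-bromo-6-methoxybenzoyl)-3-ethyl-5-oxohexanoate (racemic mixture of diastereomers, not isolated) | COC(=O)C(C(CC)CC(C)=O)C(=O)c1c(OC)cccc1Br | intermediate
8 | rac-trans-4-(2-bromo-6-methoxybenzoyl)-5-ethylcyclohexane-1,3-dione | CC[C@@H]1CC(=O)CC(=O)[C@H]1C(=O)c1c(OC)cccc1Br | intermediate
9 | (2-bromo-6-methoxyphenyl)(2-ethyl-6-hydroxy-4-methoxyphenyl)methanone | CCc1cc(OC)cc(O)c1C(=O)c1c(OC)cccc1Br | intermediate
10 | (2-bromo-6-methoxyphenyl)(2-ethyl-4,6-dimethoxyphenyl)methanone | CCc1cc(OC)cc(OC)c1C(=O)c1c(OC)cccc1Br | intermediate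
11 | 4-methoxy-6-methyl-2H-pyran-2-one | COc1cc(C)oc(=O)c1 | starting material
12 | 6-(bromomethyl)-4-methoxy-2H-pyran-2-one | COc1cc(CBr)oc(=O)c1 | intermediate
13 | [(4-methoxy-2-oxo-2H-pyran-6-yl)methyl]zinc bromide (not isolated) | COc1cc(C[Zn]Br)oc(=O)c1 | intermediate
14 | 6-[2-(2-ethyl-4,6-dimethoxybenzoyl)-3-methoxybenzyl]-4-methoxy-2H-pyran-2-one | CCc1cc(OC)cc(OC)c1C(=O)c1c(OC)cccc1Cc1cc(OC)cc(=O)o1 | intermediate
15 | 6-[2-(2-ethyl-4,6-dihydroxybenzoyl)-3-hydroxybenzyl]-4-hydroxy-2H-pyran-2-one | CCc1cc(O)cc(O)c1C(=O)c1c(O)cccc1Cc1cc(O)cc(=O)o1 | target

## Step count and least certain steps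

Total step count: 8. Longest linear sequence: 7 steps (steps 1, 2, 3, 4, 5, 7 and 8); step 6 is a one-step side branch.

**Step 3 (key step).** The most likely failure is stalling after the Michael addition. Adduct 7 rests as its stabilized keto ester enolate, so little of the reactive methyl ketone enolate is present and the Claisen closure may be slow. Aldol closure onto the aryl ketone followed by dehydration, or slow displacement of the ortho bromide by an enolate oxygen on long reflux, could then take over.
Fallback, from 6 and 2 back to 10: the annulation is run with the donor for which it is routine. Dimethyl malonate and 6 with NaOMe in methanol should give methyl 2-ethyl-4,6-dioxocyclohexane-1-carboxylate F1. Aqueous NaOH, then acid and heat, remove the ester group to give 5-ethylcyclohexane-1,3-dione F2. Iodine in methanol, completed by MeI and K2CO3, should give 1-ethyl-3,5-dimethoxybenzene F3. Friedel–Crafts acylation of F3 with acid chloride 2 (SnCl4, CH2Cl2, 0 °C), para to one methoxy group and next to ethyl, should then give 10. This gives up the advantage of never acylating ring A and accepts a regiochemical risk in the acylation.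

**Step 4.** The oxidation may partition badly: unproductive iodination at C2, acid-catalysed cleavage of the triketone by methanol before the vinylogous ester forms, or incomplete dehydrogenation could each lower the conversion.
Fallback, from 8 back to 10: bromination and dehydrobromination with Br2 (1 equiv) in DMF, 0 °C then 80 °C, the classical aromatization of 4-acylated cyclohexane-1,3-diones, should give the free resorcinol (2-bromo-6-methoxyphenyl)(2-ethyl-4,6-dihydroxyphenyl)methanone F4. The conditions of step 5 with excess MeI then methylate both hydroxyl groups to 10.

**Step 7.** Homocoupling during zinc insertion into the reactive bromide 12 is the main concern, followed by slow coupling beside the bulky aroyl group (leading to protodezincation) and bond formation through a ring carbon of the ambident zinc reagent.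
Fallback, from 10 back to 14: the polarity is reversed. Miyaura borylation of 10 (B2pin2, PdCl2(dppf), KOAc, dioxane, 90 °C) should give (2-ethyl-4,6-dimethoxyphenyl)[2-methoxy-6-(4,4,5,5-tetramethyl-1,3,2-dioxaborolan-2-yl)phenyl]methanone F5. Suzuki–Miyaura coupling of F5 with bromide 12 (Pd(PPh3)4, K3PO4, dioxane, 60 °C) then gives 14 without any organozinc.

**Step 8.** One ether may cleave incompletely (most likely the non-chelated para ether of ring A), or the Lewis acid may activate the ketone towards attack by C5 of the pyranone, leading to cyclization and dehydration.
Fallback, from 10 back to 15: the aryl ethers are cleaved before ring C is present. BBr3 on 10 should give (2-bromo-6-hydroxyphenyl)(2-ethyl-4,6-dihydroxyphenyl)methanone F6. Negishi coupling of F6 with excess 13, added slowly under the Pd(OAc)2/SPhos conditions that tolerate acidic O–H groups, should give 6-[2-(2-ethyl-4,6-dihydroxybenzoyl)-3-hydroxybenzyl]-4-methoxy-2H-pyran-2-one F7. The remaining vinylogous methyl ester is then cleaved with iodotrimethylsilane made from TMSCl and NaI in MeCN, giving 15 after aqueous work-up.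

## Further compounds

F1 | step 3 | methyl 2-ethyl-4,6-dioxocyclohexane-1-carboxylate (racemic, trans) | CC[C@@H]1CC(=O)CC(=O)[C@H]1C(=O)OC
F2 | step 3 | 5-ethylcyclohexane-1,3-dione | CCC1CC(=O)CC(=O)C1
F3 | step 3 | 1-ethyl-3,5-dimethoxybenzene | CCc1cc(OC)cc(OC)c1
F4 | step 4 | (2-bromo-6-methoxyphenyl)(2-ethyl-4,6-dihydroxyphenyl)methanone | CCc1cc(O)cc(O)c1C(=O)c1c(OC)cccc1Br
F5 | step 7 | (2-ethyl-4,6-dimethoxyphenyl)[2-methoxy-6-(4,4,5,5-tetramethyl-1,3,2-dioxaborolan-2-yl)phenyl]methanone | CCc1cc(OC)cc(OC)c1C(=O)c1c(OC)cccc1B1OC(C)(C)C(C)(C)O1
F6 | step 8 | (2-bromo-6-hydroxyphenyl)(2-ethyl-4,6-dihydroxyphenyl)methanone | CCc1cc(O)cc(O)c1C(=O)c1c(O)cccc1Br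
F7 | step 8 | 6-[2-(2-ethyl-4,6-dihydroxybenzoyl)-3-hydroxybenzyl]-4-methoxy-2H-pyran-2-one | CCc1cc(O)cc(O)c1C(=O)c1c(O)cccc1Cc1cc(OC)cc(=O)o1
A1 | alternative 1 | 3-hydroxy-2H-pyran-2-one | O=c1occcc1O
A2 | alternative 1 | 5-[(tert-butyldimethylsilyl)oxy]-1-(2-ethyl-4,6-dimethoxyphenyl)pent-2-yn-1-one | CCc1cc(OC)cc(OC)c1C(=O)C#CCCO[Si](C)(C)C(C)(C)C
A3 | alternative 1 | [2-(2-((tert-butyldimethylsilyl)oxy)ethyl)-6-hydroxyphenyl](2-ethyl-4,6-dimethoxyphenyl)methanone | CCc1cc(OC)cc(OC)c1C(=O)c1c(O)cccc1CCO[Si](C)(C)C(C)(C)C
A4 | alternative 2 | tert-butyl 6-[2-(2-ethyl-4,6-dimethoxybenzoyl)-3-methoxyphenyl]-3-oxohex-4-ynoate | CCc1cc(OC)cc(OC)c1C(=O)c1c(OC)cccc1CC#CC(=O)CC(=O)OC(C)(C)C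
A5 | alternative 2 | 6-[2-(2-ethyl-4,6-dimethoxybenzoyl)-3-methoxybenzyl]-4-hydroxy-2H-pyran-2-one | CCc1cc(OC)cc(OC)c1C(=O)c1c(OC)cccc1Cc1cc(O)cc(=O)o1
A6 | alternative 3 | 2-[2-(2-allyl-6-methoxyphenyl)-2-oxoethyl]-6-ethyl-4H-pyran-4-one | CCc1cc(=O)cc(CC(=O)c2c(OC)cccc2CC=C)o1
A7 | alternative 3 | 1-(2-allyl-6-methoxyphenyl)nonane-1,3,5,7-tetraone | CCC(=O)CC(=O)CC(=O)CC(=O)c1c(OC)cccc1CC=C
A8 | alternative 3 | (2-allyl-6-methoxyphenyl)(2-ethyl-4,6-dihydroxyphenyl)methanone | CCc1cc(O)cc(O)c1C(=O)c1c(OC)cccc1CC=C
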